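**Retrosynthetic overview**
- Kukoamine A is C2-symmetric about the C2–C3 bond of its central N–CH2–CH2–CH2–CH2–N (butane-1,4-diyl) unit. Each of these two carbons lies two atoms from a secondary amine nitrogen, so each half is an N-substituted β-alanine minus CO2.
- Key disconnection: anodic decarboxylative (Kolbe) homo-dimerisation of one protected β-amino acid. It joins two carbons of like polarity and doubles the molecule in one operation.
- The monomer comes from propane-1,3-diamine, tert-butyl acrylate (aza-Michael) and dihydrocaffeic acid (chemoselective amide formation at the primary amine).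
- The amine and both phenols are masked as benzyl carbamate and benzyl carbonates. These are electron-poor and anodically inert, and one hydrogenolysis removes all of them at the end.
- No ring is formed in the route. The two 3,4-dihydroxyphenyl rings are bought in intact with dihydrocaffeic acid.

Key step: step 6

Remark: the target has no stereocentre and no stereogenic double bond, so it is one achiral compound and no step has to set configuration. It is made as the free base drawn.

**Route**

Step 1
Reactants: 1 propane-1,3-diamine (large excess); 2 tert-butyl acrylate
Product: 3 tert-butyl 3-[(3-aminopropyl)amino]propanoate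
Conditions: 1 (8–10 equiv), MeOH, 0 °C to rt, slow addition of 2; excess 1 removed in vacuo
Reagents that add atoms: none
Why: Aza-Michael addition of a primary amine to an acrylate, in which the large excess of the symmetric diamine should hold the reaction at the mono-adduct and the tert-butyl ester resists aminolysis.

Step 2
Reactants: 4 dihydrocaffeic acid [3-(3,4-dihydroxyphenyl)propanoic acid]
Product: 5 2,5-dioxopyrrolidin-1-yl 3-(3,4-dihydroxyphenyl)propanoate (N-hydroxysuccinimide ester)
Conditions: N-hydroxysuccinimide, DCC, THF, 0 °C to rt, Ar; urea filtered off
Reagents that add atoms: N-hydroxysuccinimide, O=C1CCC(=O)N1O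
Why: Carbodiimide (Steglich-type) activation of the acid and trapping by N-hydroxysuccinimide should give the isolable active ester, since without added base the catechol hydroxyls are not acylated.

Step 3
Reactants: 3 tert-butyl 3-[(3-aminopropyl)amino]propanoate; 5 N-hydroxysuccinimide ester of dihydrocaffeic acid
Product: 6 tert-butyl 3-({3-[3-(3,4-dihydroxyphenyl)propanamido]propyl}amino)propanoate
Conditions: Et3N, CH2Cl2/THF, −20 to 0 °C, Ar, slow addition of 5
Reagents that add atoms: none
Why: Chemoselective aminolysis of an active ester, in which the unhindered primary amine should react far faster than the more hindered, less basic secondary β-amino-ester nitrogen (the usual selectivity in polyamine acylation), while Et3N keeps the primary amine unprotonated as N-hydroxysuccinimide is released.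

Step 4
Reactants: 6 tert-butyl 3-({3-[3-(3,4-dihydroxyphenyl)propanamido]propyl}amino)propanoate
Product: 7 tert-butyl 3-[(benzyloxycarbonyl){3-[3-(3,4-bis{[(benzyloxy)carbonyl]oxy}phenyl)propanamido]propyl}amino]propanoate
Conditions: CbzCl (3.3 equiv), Et3N, CH2Cl2, 0 °C to rt, Ar
Reagents that add atoms: benzyl chloroformate, O=C(Cl)OCc1ccccc1
Why: Acylation with a chloroformate (Schotten–Baumann type) should convert the secondary amine into the benzyl carbamate and both phenols into benzyl carbonates while the amide N–H stays untouched, which makes nitrogen and arene electron-poor for the anodic step.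

Step 5
Reactants: 7 tris-Cbz tert-butyl ester
Product: 8 3-[(benzyloxycarbonyl){3-[3-(3,4-bis{[(benzyloxy)carbonyl]oxy}phenyl)propanamido]propyl}amino]propanoic acid
Conditions: TFA/CH2Cl2 (1:2), 0 °C to rt; co-evaporation with toluene to remove all TFA
Reagents that add atoms: none
Why: Acidolysis of the tert-butyl ester with loss of isobutene should free the carboxylic acid, since benzyl carbamate, aryl benzyl carbonates and the amide are stable to TFA at room temperature.

Step 6
Reactants: 8 carboxylic acid (two molecules)
Product: 9 N4,N9-bis(benzyloxycarbonyl)-N1,N12-bis{3-[3,4-bis({[(benzyloxy)carbonyl]oxy})phenyl]propanoyl}spermine (hexa-Cbz kukoamine A)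
Conditions: Pt anode, Pt cathode, undivided cell, constant current (ca. 200 mA cm−2), MeOH/pyridine (4:1), Et3N (0.1 equiv), 10–15 °C, ca. 2 F mol−1, stopped before the acid is fully consumed
Reagents that add atoms: none
Why: Kolbe electrolysis: the carboxylate of 8 is oxidised by one electron at the platinum anode, the acyloxy radical loses CO2, and two of the resulting primary radicals R(Cbz)N–CH2–CH2•, formed side by side at high surface concentration, combine to the central C–C bond of the butane-1,4-diyl chain, a union of two carbons of like polarity. The closest known reaction type is the Kolbe homo-coupling of carbamate-protected amino acids whose carboxyl group sits two carbons from nitrogen (N-acyl β-alanines, aspartic acid α-esters), which gives protected 1,4-diamines. No ring is closed and no stereocentre is formed, so neither a mode of closure nor a stereocontrol element is involved. The step needs radical dimerisation to win over further oxidation of the radical to a cation (Hofer–Moest path) and over oxidation of the arenes and of the C–H bonds next to nitrogen. The radical is primary and unstabilised and therefore hard to oxidise, the catechols are held as electron-poor bis(carbonates) and the amine as a carbamate so that they should be oxidised only above the working potential, and a carboxylate layer on smooth platinum in weakly acidic methanol at high current density is the established regime for the dimer. Being a homo-coupling, the step has no cross-selectivity problem.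

Step 7
Reactants: 9 hexa-Cbz kukoamine A
Product: 10 kukoamine A, N1,N12-bis[3-(3,4-dihydroxyphenyl)propanoyl]spermine
Conditions: H2 (1 atm), 10% Pd/C, THF/MeOH, rt; filtration and concentration under Ar
Reagents that add atoms: none
Why: Catalytic hydrogenolysis of the benzylic C–O bonds of the two carbamates and four carbonates, followed by spontaneous loss of CO2, should release both secondary amines and both catechols under neutral conditions, so the target is obtained directly as the free base.

**Compound list**
1 | propane-1,3-diamine | NCCCN | starting material
2 | tert-butyl acrylate | C=CC(=O)OC(C)(C)C | starting material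
3 | tert-butyl 3-[(3-aminopropyl)amino]propanoate | NCCCNCCC(=O)OC(C)(C)C | intermediate
4 | dihydrocaffeic acid, 3-(3,4-dihydroxyphenyl)propanoic acid | OC(=O)CCc1ccc(O)c(O)c1 | starting material
5 | 2,5-dioxopyrrolidin-1-yl 3-(3,4-dihydroxyphenyl)propanoate | O=C(CCc1ccc(O)c(O)c1)ON1C(=O)CCC1=O | intermediate
6 | tert-butyl 3-({3-[3-(3,4-dihydroxyphenyl)propanamido]propyl}amino)propanoate | O=C(CCc1ccc(O)c(O)c1)NCCCNCCC(=O)OC(C)(C)C | intermediate
7 | tert-butyl 3-[(benzyloxycarbonyl){3-[3-(3,4-bis{[(benzyloxy)carbonyl]oxy}phenyl)propanamido]propyl}amino]propanoate | O=C(CCc1ccc(OC(=O)OCc2ccccc2)c(OC(=O)OCc2ccccc2)c1)NCCCN(C(=O)OCc1ccccc1)CCC(=O)OC(C)(C)C | intermediate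
8 | 3-[(benzyloxycarbonyl){3-[3-(3,4-bis{[(benzyloxy)carbonyl]oxy}phenyl)propanamido]propyl}amino]propanoic acid | O=C(CCc1ccc(OC(=O)OCc2ccccc2)c(OC(=O)OCc2ccccc2)c1)NCCCN(C(=O)OCc1ccccc1)CCC(=O)O | intermediate
9 | N4,N9-bis(benzyloxycarbonyl)-N1,N12-bis{3-[3,4-bis({[(benzyloxy)carbonyl]oxy})phenyl]propanoyl}spermine | O=C(CCc1ccc(OC(=O)OCc2ccccc2)c(OC(=O)OCc2ccccc2)c1)NCCCN(C(=O)OCc1ccccc1)CCCCN(C(=O)OCc1ccccc1)CCCNC(=O)CCc1ccc(OC(=O)OCc2ccccc2)c(OC(=O)OCc2ccccc2)c1 | intermediate
10 | kukoamine A | O=C(CCc1ccc(O)c(O)c1)NCCCNCCCCNCCCNC(=O)CCc1ccc(O)c(O)c1 | target

**Step count and risks**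

Total step count: 7. Longest linear sequence: 6 (steps 1, 3, 4, 5, 6, 7; the branch through step 2 is equally long).

Steps most likely to fail:

1. Step 6 (key step). What may go wrong: anodic oxidation of the arenes or of the C–H bonds next to the carbamate nitrogen in competition with carboxylate oxidation; further oxidation of the radical to a cation with capture by methanol or by the carbamate carbonyl; disproportionation of the radicals; passivation of the anode; methanolysis of the aryl carbonates once the medium turns basic near full conversion. Fallback: the same central bond is made by olefin metathesis instead of radical coupling. The fallback sets out from 1 and comes back to the route at 10. Compound 1 in large excess is mono-alkylated with allyl bromide (THF, 0 °C) to N1-allylpropane-1,3-diamine F1. Its primary amine is acylated with 5 as in step 3 to give N-[3-(allylamino)propyl]-3-(3,4-dihydroxyphenyl)propanamide F2. CbzCl and Et3N as in step 4 give benzyl allyl{3-[3-(3,4-bis{[(benzyloxy)carbonyl]oxy}phenyl)propanamido]propyl}carbamate F3. Self-metathesis of the terminal alkene (second-generation ruthenium alkylidene catalyst, CH2Cl2, 40 °C, ethene purged) joins the two allyl termini to the but-2-ene-1,4-diyl dimer, hexa-Cbz 6,7-didehydrokukoamine A F4 (E isomer expected to predominate; the geometry is of no consequence). Hydrogenation over Pd/C then saturates the alkene and removes all six Cbz groups in one operation to give 10.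

2. Step 3. What may go wrong: loss of chemoselectivity between the primary and the secondary amine (double acylation or acylation at the wrong nitrogen), made worse if the primary amine is protonated by the released N-hydroxysuccinimide or by the catechol. Fallback: the amide is made before the secondary amine exists. The fallback sets out from 1 and 5 and comes back at 6. Compound 5 is added slowly to a large excess of 1 (THF, 0 °C, Ar), which should give only mono-acylation, N-(3-aminopropyl)-3-(3,4-dihydroxyphenyl)propanamide F5. After removal of excess 1, aza-Michael addition of F5 to 2 (1.0 equiv, MeOH, rt) gives 6.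

3. Step 4. What may go wrong: incomplete triple acylation, closure of the five-membered cyclic carbonate on the catechol after the first O-acylation, or degradation of the chloroformate by the tertiary amine base. Fallback: nitrogen and oxygen are protected in two separate stages with different acyl donors. The fallback sets out from 6 and comes back at 7. N-(benzyloxycarbonyloxy)succinimide (1.05 equiv, CH2Cl2, 0 °C), which does not acylate phenols, gives tert-butyl 3-[(benzyloxycarbonyl){3-[3-(3,4-dihydroxyphenyl)propanamido]propyl}amino]propanoate F6. The catechol of F6 is then converted into the bis(benzyl carbonate) with benzyl chloroformate in pyridine at 0 °C, where no free phenoxide is present to close the cyclic carbonate, to give 7.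

**Further compounds**
F1 | step 6 | N1-allylpropane-1,3-diamine | NCCCNCC=C
F2 | step 6 | N-[3-(allylamino)propyl]-3-(3,4-dihydroxyphenyl)propanamide | O=C(CCc1ccc(O)c(O)c1)NCCCNCC=C
F3 | step 6 | benzyl allyl{3-[3-(3,4-bis{[(benzyloxy)carbonyl]oxy}phenyl)propanamido]propyl}carbamate | O=C(CCc1ccc(OC(=O)OCc2ccccc2)c(OC(=O)OCc2ccccc2)c1)NCCCN(C(=O)OCc1ccccc1)CC=C
F4 | step 6 | hexa-Cbz (E)-6,7-didehydrokukoamine A | O=C(CCc1ccc(OC(=O)OCc2ccccc2)c(OC(=O)OCc2ccccc2)c1)NCCCN(C(=O)OCc1ccccc1)C/C=C/CN(C(=O)OCc1ccccc1)CCCNC(=O)CCc1ccc(OC(=O)OCc2ccccc2)c(OC(=O)OCc2ccccc2)c1
F5 | step 3 | N-(3-aminopropyl)-3-(3,4-dihydroxyphenyl)propanamide | NCCCNC(=O)CCc1ccc(O)c(O)c1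
F6 | step 4 | tert-butyl 3-[(benzyloxycarbonyl){3-[3-(3,4-dihydroxyphenyl)propanamido]propyl}amino]propanoate | O=C(CCc1ccc(O)c(O)c1)NCCCN(C(=O)OCc1ccccc1)CCC(=O)OC(C)(C)C
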